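The eleven-membered ring (C1 bearing the methylene, C2=C3, C4Me2, C5–O, C6, C7, C8(Me)=C9, C10, C11) is uncovered, not closed. Because C3 and C8 sit 1,6 to each other, a bond imagined between them gives a trans-fused bicycle: cyclohexane C3–C8 fused to cycloheptane C3, C8–C11, C1, C2, a homologue of the Wieland–Miescher ketone. The key step reverses this: a C3 alkoxide expels a C9 mesylate, cutting the fusion bond and giving at once the eleven-membered ring, the (E)-C8=C9 alkene and a C3 ketone, which is trapped in the same flask as its dienyl triflate. The precursor carries C3–OH trans and C9–OMs cis to the C8 methyl, C4Me2, a C5 silyl ether and the C1 methylene.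

Key step: step 14

Remarks.
- Labels: C1–C11 are the target ring atoms defined above; they are kept for the bicyclic intermediates, and all CIP descriptors below use these labels.
- Stereochemical check against the target: C5 is R from step 6 onward. The fragmentation substrate needs C9–O cis and C3–O trans to the C8 methyl, and the SMILES of 17 encodes this.
- Source of chirality: the amino acid of step 2, whose enantiomer is chosen to deliver the (8R)-enedione 6.

Step 1
Reactants: 1 cycloheptane-1,3-dione; 2 iodomethane
Product: 3 2-methylcycloheptane-1,3-dione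
Conditions: K2CO3, acetone, reflux
Reagents that add atoms: iodomethane (compound 2), CI
Why: C-alkylation of the 1,3-diketone enolate (the seven-membered dione behaves like an open-chain β-diketone) should give the 2-methyl dione.

Step 2
Reactants: 3 2-methylcycloheptane-1,3-dione; 4 methyl vinyl ketone
Product: 6 (8R)-enedione [(4aR)-4a-methyl-4,4a,6,7,8,9-hexahydro-3H-benzo[7]annulene-2,5-dione; C5 and C9 ketones; C3=C4 alkene; C8 methyl], via triketone 5 (not isolated)
Conditions: Et3N (cat.), EtOAc, rt; evaporate; phenylalanine (its enantiomer chosen for 8R), (1S)-(+)-10-camphorsulfonic acid, DMF, 30 → 70 °C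
Reagents that add atoms: methyl vinyl ketone (compound 4), CC(=O)C=C
Why: a base-catalysed Michael addition gives triketone 5 and an amino-acid-mediated enamine aldol condensation (Robinson annulation of the Hajos–Parrish–Eder–Sauer–Wiechert type) closes the cyclohexenone, the amino acid selecting between the two enantiotopic ring carbonyls so that the quaternary C8 is R.

Step 3
Reactants: 6 (8R)-enedione
Product: 7 (8R,9R)-hydroxy enone (C9–OH cis to the C8 methyl; C5 enone kept)
Conditions: NaBH4 (0.3 equiv), EtOH, −10 °C
Reagents that add atoms: none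
Why: borohydride reduction is chemoselective for the saturated C9 ketone over the conjugated C5 carbonyl, and hydride should approach C9 from the face opposite the adjacent C8 methyl, placing C9–OH cis to that methyl (9R).

Step 4
Reactants: 7 (8R,9R)-hydroxy enone
Product: 8 (8R,9R)-C9 triethylsilyl ether
Conditions: Et3SiCl, imidazole, DMF, rt
Reagents that add atoms: chlorotriethylsilane, CC[Si](Cl)(CC)CC
Why: standard silylation of a secondary alcohol, the TES ether being chosen because it survives alkoxide, hydride, ylide and peracid and can later be removed beside a TBS ether.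

Step 5
Reactants: 8 (8R,9R)-C9 triethylsilyl ether; 2 iodomethane
Product: 9 (8R,9R)-β,γ-unsaturated ketone (C5 ketone; C4Me2; C2=C3 alkene; C9–OTES)
Conditions: KOtBu, tBuOH/THF, 0 °C → rt
Reagents that add atoms: iodomethane (compound 2), CI
Why: deconjugative α,α-dialkylation, in which γ-deprotonation gives the extended dienolate that is methylated twice at C4, moves the alkene to C2=C3 and leaves C8 and C9 untouched.

Step 6
Reactants: 9 (8R,9R)-β,γ-unsaturated ketone
Product: 10 (5R,8R,9R)-alcohol (C5–OH cis to the C8 methyl)
Conditions: LiAlH4, Et2O, −20 → 0 °C; aq. NaOH work-up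
Reagents that add atoms: none
Why: hydride reduction by axial attack on C5 from the face opposite the axial C4 methyl and the C8 methyl should give the equatorial C5–OH cis to the C8 methyl (5R), as in 4,4-dimethyl-3-oxo terpenoid rings.

Step 7
Reactants: 10 (5R,8R,9R)-alcohol
Product: 11 (5R,8R,9R)-bis-silyl ether (C5–OTBS; C9–OTES)
Conditions: TBSOTf, 2,6-lutidine, CH2Cl2, −78 → 0 °C
Reagents that add atoms: tert-butyldimethylsilyl trifluoromethanesulfonate, CC(C)(C)[Si](C)(C)OS(=O)(=O)C(F)(F)F
Why: silylation with a silyl triflate is the reliable way to protect a neopentylic secondary alcohol.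

Step 8
Reactants: 11 (5R,8R,9R)-bis-silyl ether
Product: 12 (5R,8R,9R)-enone (C1 ketone conjugated with C2=C3)
Conditions: Rh2(cap)4 (dirhodium tetracaprolactamate, cat.), tBuOOH, K2CO3, CH2Cl2, rt
Reagents that add atoms: tert-butyl hydroperoxide, CC(C)(C)OO
Why: allylic C–H oxidation with tert-butyl hydroperoxide under dirhodium catalysis should be regiospecific, since C1 is the only allylic position bearing hydrogen (C4 and C8 are quaternary).

Step 9
Reactants: 12 (5R,8R,9R)-enone
Product: 13 (5R,8R,9R)-diene (C1 methylene conjugated with C2=C3)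
Conditions: Ph3PCH3Br, KOtBu, THF, 0 °C → rt
Reagents that add atoms: methyltriphenylphosphonium bromide, C[P+](c1ccccc1)(c1ccccc1)c1ccccc1.[Br-]
Why: Wittig methylenation of the unhindered enone carbonyl gives the 2-substituted 1,3-diene without touching the silyl ethers.

Step 10
Reactants: 13 (5R,8R,9R)-diene
Product: 14 (2R,3S,5R,8S,9R)-vinyl epoxide (C2–C3 epoxide trans to the C8 methyl; C1 methylene)
Conditions: mCPBA, NaHCO3, CH2Cl2, −20 → 0 °C
Reagents that add atoms: 3-chloroperoxybenzoic acid, OOC(=O)c1cccc(Cl)c1
Why: Prilezhaev epoxidation should take the more substituted C2=C3 bond of the diene from the face opposite the C8 methyl and the axial C4 methyl, which sets the C3–O bond trans to the C8 methyl (2R,3S).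

Step 11
Reactants: 14 (2R,3S,5R,8S,9R)-vinyl epoxide
Product: 15 (3S,5R,8S,9R)-tertiary alcohol (C3–OH trans to the C8 methyl; C2H2; C1 methylene; C5–OTBS; C9–OTES)
Conditions: Pd2(dba)3·CHCl3 (cat.), PBu3, HCO2H, Et3N, 1,4-dioxane, rt
Reagents that add atoms: none
Why: zerovalent palladium opens the vinyl epoxide to a π-allyl complex spanning C2, C1 and the methylene carbon, and hydride from formate is delivered to the internal terminus C2 (palladium–formate hydrogenolysis of an alkenyl oxirane, a Tsuji–Trost-type reduction), so the C1 methylene and the C3–O configuration are kept.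

Step 12
Reactants: 15 (3S,5R,8S,9R)-tertiary alcohol
Product: 16 (3S,5R,8S,9R)-C3,C9-diol (C5–OTBS kept)
Conditions: PPTS, MeOH/CH2Cl2, 0 °C → rt
Reagents that add atoms: none
Why: acid-catalysed methanolysis cleaves a triethylsilyl ether far faster than a tert-butyldimethylsilyl ether (selective desilylation), freeing only C9–OH.

Step 13
Reactants: 16 (3S,5R,8S,9R)-C3,C9-diol
Product: 17 (3S,5R,8S,9R)-C9 mesylate (C3–OH free; C5–OTBS; C1 methylene)
Conditions: MsCl, Et3N, CH2Cl2, −10 → 0 °C
Reagents that add atoms: methanesulfonyl chloride, CS(=O)(=O)Cl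
Why: mesylation through the sulfene takes the secondary C9–OH with retention at C9 and leaves the tertiary, doubly neopentylic C3–OH untouched.

Step 14
Reactants: 17 (3S,5R,8S,9R)-C9 mesylate
Product: 20 (2Z,5R,8E)-dienyl triflate (C3–OTf; C1 trans to C4 across C2=C3; C1 methylene; C5–OTBS), via cycloundecenone 18 (not isolated), via potassium dienolate 19 (not isolated)
Conditions: KN(SiMe3)2 (1.1 equiv), THF, −78 → 0 °C; KN(SiMe3)2 (1.2 equiv), −78 → 0 °C; PhNTf2 (1.4 equiv), −78 → 0 °C
Reagents that add atoms: N-phenylbis(trifluoromethanesulfonimide), O=S(=O)(N(c1ccccc1)S(=O)(=O)C(F)(F)F)C(F)(F)F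
Why: KN(SiMe3)2 deprotonates the tertiary C3–OH, and in the alkoxide the oxygen lone pair forms the C3=O bond while the C3–C8 σ bond, antiperiplanar to C9–OMs, becomes the C8=C9 π bond and mesylate leaves in one concerted heterolytic step (Wharton–Grob fragmentation), the closest known reaction type being the base-induced fragmentation of cyclic 1,3-diol monosulfonates to medium-ring (E)-cycloalkenones. No ring is closed and no stereocentre is made: the eleven-membered ring C1–C11 of ketone 18 appears when the zero-atom bridge of the six/seven bicycle is cut, so no medium-ring closure has to be paid for, and C3, C8 and C9 lose their stereogenicity while C5 is untouched. The first selectivity needed is E at C8=C9, and the substrate secures it, since with the trans ring fusion and the C9–O bond cis to the C8 methyl the only conformer that holds C9–O anti to C3–C8 also holds C10 anti to C7. The C2 hydrogens of ketone 18 are activated by both the carbonyl and the C1 methylene, so unreacted alkoxide and the second portion of base draw it into dienolate 19 (C4 is quaternary, so enolisation can only go toward C2), which funnels all material through the fragmentation and keeps the C1 methylene out of conjugation. The second selectivity is the dienolate geometry, where allylic strain with the quaternary C4 should place C1 cis to the oxygen, as in tert-alkyl ketone enolates. PhNTf2 then sulfonylates the dienolate on oxygen (enol triflate formation) and fixes that geometry in triflate 20.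

Step 15
Reactants: 20 (2Z,5R,8E)-dienyl triflate
Product: 21 (2E,5R,8E)-triene TBS ether
Conditions: Pd(OAc)2 (cat.), PPh3, HCO2H, Bu3N, DMF, 60 °C
Reagents that add atoms: none
Why: oxidative addition of the dienyl triflate to zerovalent palladium, formate-to-hydride exchange and reductive elimination with retention (palladium-catalysed formate reduction of an enol triflate) should give the (2E)-alkene of the conjugated diene.

Step 16
Reactants: 21 (2E,5R,8E)-triene TBS ether
Product: 22 (1R,3E,8E)-2,2,9-trimethyl-5-methylidenecycloundeca-3,8-dien-1-ol (the free C5 alcohol)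
Conditions: Bu4NF, THF, rt → 45 °C
Reagents that add atoms: none
Why: fluoride-mediated desilylation frees the C5 alcohol without touching the triene or the C5 configuration.

Step 17
Reactants: 23 vanillic acid
Product: 24 4-acetoxy-3-methoxybenzoic acid
Conditions: NaOH (aq), Ac2O, 0 °C; then HCl
Reagents that add atoms: acetic anhydride, CC(=O)OC(C)=O
Why: Schotten–Baumann acetylation in aqueous base acylates the phenoxide while the carboxylate stays unreactive, giving the phenol-protected acid.

Step 18
Reactants: 24 4-acetoxy-3-methoxybenzoic acid; 22 (1R,3E,8E)-2,2,9-trimethyl-5-methylidenecycloundeca-3,8-dien-1-ol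
Product: 26 (1R,3E,8E)-2,2,9-trimethyl-5-methylidenecycloundeca-3,8-dien-1-yl 4-acetoxy-3-methoxybenzoate, via acid chloride 25 (not isolated)
Conditions: (COCl)2, DMF (cat.), CH2Cl2, 0 °C → rt, evaporate; 22, Et3N, DMAP, CH2Cl2, 0 °C → rt
Reagents that add atoms: none
Why: the acid is activated as its chloride with oxalyl chloride and DMF, and DMAP-catalysed acylation of the hindered C5 alcohol then occurs on oxygen with retention at C5 (nucleophilic acyl substitution).

Step 19
Reactants: 26 (1R,3E,8E)-2,2,9-trimethyl-5-methylidenecycloundeca-3,8-dien-1-yl 4-acetoxy-3-methoxybenzoate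
Product: 27 (1R,3E,8E)-2,2,9-trimethyl-5-methylidenecycloundeca-3,8-dien-1-yl 4-hydroxy-3-methoxybenzoate (target)
Conditions: pyrrolidine, CH2Cl2, 0 °C → rt
Reagents that add atoms: none
Why: aminolysis cleaves the aryl acetate, a far better acylating agent than the hindered alkyl aroate, and releases the phenol of the target (chemoselective deacetylation).

Compound list
1 | cycloheptane-1,3-dione | O=C1CCCCC(=O)C1 | starting material
2 | iodomethane | CI | starting material
3 | 2-methylcycloheptane-1,3-dione | CC1C(=O)CCCCC1=O | intermediate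
4 | methyl vinyl ketone (but-3-en-2-one) | CC(=O)C=C | starting material
5 | 2-methyl-2-(3-oxobutyl)cycloheptane-1,3-dione (not isolated) | CC(=O)CCC1(C)C(=O)CCCCC1=O | intermediate
6 | (8R)-enedione, (4aR)-4a-methyl-4,4a,6,7,8,9-hexahydro-3H-benzo[7]annulene-2,5-dione | C[C@@]12CCC(=O)C=C1CCCCC2=O | intermediate
7 | (8R,9R)-hydroxy enone, C9–OH cis to the C8 methyl | C[C@@]12CCC(=O)C=C1CCCC[C@H]2O | intermediate
8 | (8R,9R)-C9 triethylsilyl ether of 7 | C[C@@]12CCC(=O)C=C1CCCC[C@H]2O[Si](CC)(CC)CC | intermediate
9 | (8R,9R)-β,γ-unsaturated ketone: C5 ketone, C4Me2, C2=C3, C9–OTES | C[C@@]12CCC(=O)C(C)(C)C1=CCCC[C@H]2O[Si](CC)(CC)CC | intermediate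
10 | (5R,8R,9R)-alcohol, C5–OH cis to the C8 methyl | C[C@@]12CC[C@@H](O)C(C)(C)C1=CCCC[C@H]2O[Si](CC)(CC)CC | intermediate
11 | (5R,8R,9R)-bis-silyl ether: C5–OTBS, C9–OTES | C[C@@]12CC[C@@H](O[Si](C)(C)C(C)(C)C)C(C)(C)C1=CCCC[C@H]2O[Si](CC)(CC)CC | intermediate
12 | (5R,8R,9R)-enone: C1 ketone conjugated with C2=C3 | C[C@@]12CC[C@@H](O[Si](C)(C)C(C)(C)C)C(C)(C)C1=CC(=O)CC[C@H]2O[Si](CC)(CC)CC | intermediate
13 | (5R,8R,9R)-diene: C1 methylene conjugated with C2=C3 | C[C@@]12CC[C@@H](O[Si](C)(C)C(C)(C)C)C(C)(C)C1=CC(=C)CC[C@H]2O[Si](CC)(CC)CC | intermediate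
14 | (2R,3S,5R,8S,9R)-vinyl epoxide: C2–C3 epoxide trans to the C8 methyl | C[C@@]12CC[C@@H](O[Si](C)(C)C(C)(C)C)C(C)(C)[C@]13O[C@@H]3C(=C)CC[C@H]2O[Si](CC)(CC)CC | intermediate
15 | (3S,5R,8S,9R)-tertiary alcohol: C3–OH trans to the C8 methyl, C1 methylene, C5–OTBS, C9–OTES | C[C@@]12CC[C@@H](O[Si](C)(C)C(C)(C)C)C(C)(C)[C@@]1(O)CC(=C)CC[C@H]2O[Si](CC)(CC)CC | intermediate
16 | (3S,5R,8S,9R)-C3,C9-diol, C5–OTBS | C[C@@]12CC[C@@H](O[Si](C)(C)C(C)(C)C)C(C)(C)[C@@]1(O)CC(=C)CC[C@H]2O | intermediate
17 | (3S,5R,8S,9R)-C9 mesylate, trans-fused fragmentation precursor | CC1(C)[C@H](O[Si](C)(C)C(C)(C)C)CC[C@@]2(C)[C@H](OS(C)(=O)=O)CCC(=C)C[C@]12O | intermediate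
18 | (5R,8E)-cycloundecenone, the fragmentation product: C3 ketone, C1 methylene, C4Me2, C5–OTBS, C8 methyl (not isolated) | CC1(C)[C@H](O[Si](C)(C)C(C)(C)C)CC/C(C)=C/CCC(=C)CC1=O | intermediate
19 | potassium (2Z)-dienolate of 18 (not isolated) | C=C1/C=C(\[O-])C(C)(C)[C@H](O[Si](C)(C)C(C)(C)C)CC/C(C)=C/CC1.[K+] | intermediate
20 | (2Z,5R,8E)-dienyl triflate, C1 trans to C4 | C=C1/C=C(\OS(=O)(=O)C(F)(F)F)C(C)(C)[C@H](O[Si](C)(C)C(C)(C)C)CC/C(C)=C/CC1 | intermediate
21 | (2E,5R,8E)-triene TBS ether | C=C1/C=C/C(C)(C)[C@H](O[Si](C)(C)C(C)(C)C)CC/C(C)=C/CC1 | intermediate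
22 | (1R,3E,8E)-2,2,9-trimethyl-5-methylidenecycloundeca-3,8-dien-1-ol | C=C1/C=C/C(C)(C)[C@H](O)CC/C(C)=C/CC1 | intermediate
23 | vanillic acid | COc1cc(ccc1O)C(=O)O | starting material
24 | 4-acetoxy-3-methoxybenzoic acid | COc1cc(ccc1OC(C)=O)C(=O)O | intermediate
25 | 4-acetoxy-3-methoxybenzoyl chloride (not isolated) | COc1cc(ccc1OC(C)=O)C(Cl)=O | intermediate
26 | (1R,3E,8E)-2,2,9-trimethyl-5-methylidenecycloundeca-3,8-dien-1-yl 4-acetoxy-3-methoxybenzoate | C=C1/C=C/C(C)(C)[C@H](OC(=O)c2ccc(OC(C)=O)c(OC)c2)CC/C(C)=C/CC1 | intermediate
27 | (1R,3E,8E)-2,2,9-trimethyl-5-methylidenecycloundeca-3,8-dien-1-yl 4-hydroxy-3-methoxybenzoate | C=C1/C=C/C(C)(C)[C@H](OC(=O)c2ccc(O)c(OC)c2)CC/C(C)=C/CC1 | target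

Total step count: 19. Longest linear sequence: 18 steps (steps 1–16, 18 and 19, from cycloheptane-1,3-dione); step 17 is a one-step side branch.

Steps most likely to fail

Step 14 (key step). Elimination of the mesylate toward C10 may compete if the seven-membered ring does not hold C9–O anti to C3–C8. Sulfonylation of the crowded dienolate may be slow, so that the remaining amide base consumes the triflimide. Enolisation inside the eleven-membered ring may also be poorly selective in geometry, with C1 cis to C4, which would end in the (2Z)-diene. The fallback sets out from mesylate 17 and replaces the triflate pathway by a syn-elimination. Fragmentation with KN(SiMe3)2 as above, followed by protonation of dienolate 19 at C2 with AcOH at −78 °C, should allow ketone 18 to be isolated. Hydride reduction (LiAlH4, Et2O, −78 °C) should give the C3 carbinol F1, of which either epimer serves. The Burgess reagent (toluene, 50 °C) then dehydrates it by a cyclic syn-elimination that can only use a C2 hydrogen and prefers the transition state with C1 remote from C4, and this comes back to the route at triene 21.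

Step 10. The peracid may prefer the unhindered C1 methylene over the crowded C2=C3 bond, or show poor facial selectivity. The fallback sets out from enone 12, in which C2=C3 is the only alkene. Nucleophilic epoxidation of the enone (tBuOOH, DBU, CH2Cl2; Weitz–Scheffer type), with the hydroperoxide adding to C3 from the face opposite the C8 methyl and the axial C4 methyl, should give the C1-keto epoxide F2. Wittig methylenation of F2 (Ph3PCH3Br, KOtBu, THF) then comes back to the route at vinyl epoxide 14.

Step 2. The amino-acid-mediated aldol condensation of the seven-membered triketone may proceed with poor enantioselectivity, and this would reach the target because C8 controls C5. The fallback sets out from dione 3 and gives up catalyst control in favour of a physical resolution. Michael addition to methyl vinyl ketone 4 (Et3N, EtOAc, rt) followed by an achiral aldol condensation (pyrrolidine, AcOH, toluene, reflux) should give the racemic enedione, that is 6 together with its mirror image, the (8S)-enedione F3. Reduction as in step 3 (NaBH4, EtOH, −10 °C) gives the racemic cis hydroxy enone, 7 together with its mirror image, the (8S,9S)-hydroxy enone F4. Preparative supercritical-fluid chromatography on an amylose tris(3,5-dimethylphenylcarbamate) stationary phase (CO2/MeOH) separates the two enantiomers, and this comes back to the route at hydroxy enone 7.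

Further compounds
F1 | step 14 | (5R,8E)-C3 carbinol derived from 18, both C3 epimers | CC1(C)[C@H](O[Si](C)(C)C(C)(C)C)CC/C(C)=C/CCC(=C)CC1O
F2 | step 10 | (2S,3S,5R,8S,9R)-C1-keto epoxide: C2–C3 epoxide trans to the C8 methyl, C5–OTBS, C9–OTES | C[C@@]12CC[C@@H](O[Si](C)(C)C(C)(C)C)C(C)(C)[C@]13O[C@@H]3C(=O)CC[C@H]2O[Si](CC)(CC)CC
F3 | step 2 | (8S)-enedione, the enantiomer of 6 | C[C@]12CCC(=O)C=C1CCCCC2=O
F4 | step 2 | (8S,9S)-hydroxy enone, the enantiomer of 7 | C[C@]12CCC(=O)C=C1CCCC[C@@H]2O
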